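**Plan**
- **Cuts.** The C3–O acyl bond goes first (the trienoic acid is itself cut at C4=C5). The oxygens at C3, C12, C9 and C8 and H10 are then stripped back to (+)-aristolochene. Last, C5–C14, C5–C10 and C6–C7 are cut back to farnesyl diphosphate.
- **Enabling feature.** Methyl C15 on C4 and methyl C14 on quaternary C5 are cis and vicinal, beside ring-fusion carbon C10 of rings A and B, and C7 of ring B carries a three-carbon branch. This is the imprint of a farnesyl chain closed to a germacrene and then to a eudesmane cation that has undergone one hydride shift and one methyl shift.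
- **Forward order.** One enzymatic step closes the ten-membered ring and then rings A and B together through a transannular bond. Ring B is then oxidised (C8, H10, C9, C12), ring A is hydroxylated at C3, and the chain is joined last.
- **Stereochemistry.** C4 and C5 come from the enzyme. C10 comes from axial protonation, C9 from α-face oxidation steered by C14, and C3 from retentive hydroxylation of the equatorial C–H. The C7=C11 E geometry comes from the epoxide opening and the triene geometry from olefination.

Key step: step 3

Convention: eremophilane numbering is used (ring A = C1–C5, C10; ring B = C5–C10; C14 on C5, C15 on C4, C11–C13 on C7). Farnesyl C1 to C11 correspond to C6, C5, C4, C3, C2, C1, C10, C9, C8, C7, C11. β is the face that carries C14.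
Remark: farnesyl diphosphate is handled as its triammonium salt and drawn as the free acid. Commercial non-3-en-2-one is taken as the E isomer.

**Step 1**
Reactants: 1 (2E,6E)-farnesol
Product: 2 (2E,6E)-farnesyl bromide
Conditions: PBr3 (0.4 equiv), Et2O, 0 °C
Reagents that add atoms: phosphorus tribromide, BrP(Br)Br
Why: SN2-type bromination of the primary allylic alcohol through its phosphite ester is fast at 0 °C, so neither allylic transposition nor loss of the 2E geometry is expected.

**Step 2**
Reactants: 2 (2E,6E)-farnesyl bromide
Product: 3 (2E,6E)-farnesyl diphosphate (triammonium salt)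
Conditions: (Bu4N)3HP2O7, MeCN, rt; cation-exchange resin (NH4+ form), NH4HCO3 buffer; cellulose chromatography
Reagents that add atoms: tris(tetrabutylammonium) hydrogen diphosphate, CCCC[N+](CCCC)(CCCC)CCCC.CCCC[N+](CCCC)(CCCC)CCCC.CCCC[N+](CCCC)(CCCC)CCCC.OP(=O)([O-])OP(=O)([O-])[O-]
Why: SN2 displacement of the allylic bromide by the organic-soluble diphosphate anion is the standard diphosphorylation of prenyl halides, and ion exchange gives the water-soluble salt that the enzyme accepts.

**Step 3**
Reactants: 3 (2E,6E)-farnesyl diphosphate
Product: 5 (+)-aristolochene [(4S,5R,7S)-eremophila-9,11-diene], via (S)-germacrene A 4 (not isolated)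
Conditions: aristolochene synthase (Penicillium roqueforti, recombinant, His6-tagged, from E. coli), MgCl2 (5 mM), Tris-HCl pH 7.5, 2-mercaptoethanol, glycerol (15% v/v), pentane overlay, 25 °C
Reagents that add atoms: none
Why: Mg2+-assisted ionisation of the diphosphate gives the farnesyl cation, whose C6 is captured by the distal C7=C11 alkene (C6–C7, ten-membered ring); loss of a C12 proton leaves enzyme-bound 4, reprotonation at C1 lets the C4=C5 alkene attack C10 (C5–C10), and the C4 cation is discharged by a C5→C4 hydride shift, a C10→C5 methyl shift (C5–C14) and loss of a proton from C9. This is the native reaction of the enzyme and belongs to the ionisation-initiated cationic polycyclisations of sesquiterpene synthases. The macrocycle closes in 10-exo mode at the C7=C11 alkene, and the transannular bond closes ring A in 6-endo and ring B in 6-exo mode with respect to the C4=C5 alkene. C7 is set by the alkene face that the folded chain offers to C6, C5 by the fold of 4 and the face on which C14 arrives, and C4 by the face on which the hydride arrives; both shifts are suprafacial and run on opposite faces, which leaves C14 and C15 cis. The step needs closure of C6 onto C7 rather than onto the central alkene, retention of 4 in the active site and deprotonation at C9 rather than C1; in the substrate the 2E,6E geometry lets C6 reach C7 without prior isomerisation and every bond forms at the less substituted alkene terminus so that each cation is tertiary, while the active-site contour secures the rest, and traces of 4 and of the C1=C10 isomer are removed on AgNO3-impregnated silica.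

**Step 4**
Reactants: 5 (+)-aristolochene
Product: 6 (4S,5R,7S)-eremophila-9,11-dien-8-one (7α-isopropenyl)
Conditions: CrO3, 3,5-dimethylpyrazole, CH2Cl2, −20 °C; filtration through silica
Reagents that add atoms: chromium trioxide, O=[Cr](=O)=O
Why: Allylic oxidation with the CrO3–3,5-dimethylpyrazole complex removes hydrogen from the unhindered ring CH2 (C8) at the CH terminus of the trisubstituted alkene and gives the conjugated enone, the pattern known for isopropenyl-bearing octalin sesquiterpenes, while the 1,1-disubstituted alkene is left alone.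

**Step 5**
Reactants: 6 eremophila-9,11-dien-8-one
Product: 8 trimethylsilyl enol ether (C8=C9) of 10αH-eremophil-11-en-8-one, via lithium enolate 7 (not isolated)
Conditions: Li, NH3/THF, t-BuOH (1 equiv), −78 °C; isoprene; NH3 evaporated; Me3SiCl, Et3N, THF, 0 °C
Reagents that add atoms: chlorotrimethylsilane, C[Si](C)(C)Cl
Why: Dissolving-metal conjugate reduction protonates the C10 carbanion axially on the α face, opposite the angular C14 methyl, to give the trans-decalin, and the regiodefined C8=C9 enolate is fixed by O-silylation (reductive enolate trapping) while the isolated isopropenyl alkene is not reduced.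

**Step 6**
Reactants: 8 trimethylsilyl enol ether
Product: 10 9α-hydroxy-11,12-epoxy-10αH-eremophilan-8-one (both C11 epimers), via 9α-silyloxy epoxy ketone 9 (not isolated)
Conditions: mCPBA (2.3 equiv), CH2Cl2, −20 to 0 °C; then 10% aq. citric acid, THF, 0 °C
Reagents that add atoms: 3-chloroperoxybenzoic acid, O=C(OO)c1cccc(Cl)c1
Why: In the Rubottom oxidation the peracid attacks the electron-rich enol ether on the α face, because the β face at C9 is 1,3-diaxial to C14, and silyl migration leaves the equatorial 9α-oxygen, while the second equivalent epoxidises the isopropenyl group (Prilezhaev reaction) to C11 epimers that both serve because C11 becomes trigonal in the next step.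

**Step 7**
Reactants: 10 9α-hydroxy-11,12-epoxy-10αH-eremophilan-8-one
Product: 11 (E)-9α,12-dihydroxy-10αH-eremophil-7(11)-en-8-one
Conditions: DBU (1.2 equiv), CH2Cl2, 0 °C, short contact time
Reagents that add atoms: none
Why: E1cB opening of a β,γ-epoxy ketone: DBU enolises C7 and the C11–O bond aligned with the enolate π system breaks, and in that rotamer the tied-back epoxide CH2 lies almost in the enolate plane while the methyl stands well out of it, so C12 should sit beside C6 and the methyl over the flat C8 side, away from axial H6 and C14, giving the E alkene from both C11 epimers.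

**Step 8**
Reactants: 11 (E)-9α,12-dihydroxy-10αH-eremophil-7(11)-en-8-one
Product: 12 (E)-9α,12-diacetoxy-10αH-eremophil-7(11)-en-8-one
Conditions: Ac2O, pyridine, DMAP (cat.), CH2Cl2, 0 °C to rt
Reagents that add atoms: acetic anhydride, CC(=O)OC(C)=O
Why: DMAP-catalysed acetylation caps both hydroxyls as small esters that are stable in buffer and offer no activated C–H bond to an oxygenase, so that the hydroxyl introduced next is the only free one.

**Step 9**
Reactants: 12 (E)-9α,12-diacetoxy-10αH-eremophil-7(11)-en-8-one
Product: 13 (E)-9α,12-diacetoxy-3α-hydroxy-10αH-eremophil-7(11)-en-8-one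
Conditions: purified P450BM3 (CYP102A1) variant chosen by screening active-site libraries (positions 78, 82, 87, 328), NADP+ (cat.), D-glucose, glucose dehydrogenase, air, K2HPO4/KH2PO4 buffer pH 8.0, DMSO (2% v/v), 25 °C
Reagents that add atoms: dioxygen, O=O
Why: Proposed new method: no oxygenase is known for C3 of an eremophilane, but the oxo-iron haem oxidant abstracts hydrogen and returns hydroxyl with retention at the C–H bond held nearest to iron, and with the ketone and two acetates anchoring the polar ring B end at the channel mouth the lipophilic tip of ring A should point at the haem, where the equatorial 3α-H is the most exposed and most electron-rich secondary C–H and lies farthest from the withdrawing groups; the closest known reaction type is hydroxylation of the equatorial C3–H in ring A of trans-decalin terpenoid lactones by engineered P450BM3 variants.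

**Step 10**
Reactants: 14 (E)-non-3-en-2-one; 15 triethyl (E)-4-phosphonocrotonate
Product: 16 ethyl (2E,4E,6E)-5-methyldodeca-2,4,6-trienoate
Conditions: 15, LiN(SiMe3)2, THF, −78 °C; then 14, −78 °C to rt
Reagents that add atoms: none
Why: The vinylogous Horner–Wadsworth–Emmons olefination adds the four-carbon dienoate in one step by 1,2-attack on the enone carbonyl, keeps the 2E alkene of 15 and favours the extended 4E isomer, the 4Z isomer being removed by chromatography.

**Step 11**
Reactants: 16 ethyl (2E,4E,6E)-5-methyldodeca-2,4,6-trienoate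
Product: 17 (2E,4E,6E)-5-methyldodeca-2,4,6-trienoic acid
Conditions: LiOH, THF/MeOH/H2O, rt; then 1 M HCl to pH 3
Reagents that add atoms: lithium hydroxide, [Li+].[OH-]
Why: Saponification by acyl–oxygen cleavage at room temperature leaves the triene geometry untouched, and the all-E acid can be purified by crystallisation.

**Step 12**
Reactants: 13 (E)-9α,12-diacetoxy-3α-hydroxy-10αH-eremophil-7(11)-en-8-one; 17 (2E,4E,6E)-5-methyldodeca-2,4,6-trienoic acid
Product: 19 (E)-9α,12-diacetoxy-8-oxo-10αH-eremophil-7(11)-en-3α-yl (2E,4E,6E)-5-methyldodeca-2,4,6-trienoate, via mixed anhydride 18 (not isolated)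
Conditions: 17, 2,4,6-trichlorobenzoyl chloride, Et3N, toluene, rt; then 13, DMAP, toluene, rt
Reagents that add atoms: none
Why: In the Yamaguchi esterification DMAP attacks the mixed anhydride at the less hindered trienoyl carbonyl and the acylpyridinium acylates the only free hydroxyl, the equatorial 3α-OH, with retention at C3.

**Step 13**
Reactants: 19 diacetate trienoate
Product: 20 (3R,4R,5R,9S,10R,7(11)E)-9,12-dihydroxy-8-oxoeremophil-7(11)-en-3-yl (2E,4E,6E)-5-methyldodeca-2,4,6-trienoate (target)
Conditions: K2CO3 (0.2 equiv), degassed MeOH, 0 °C, argon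
Reagents that add atoms: none
Why: Base-catalysed transesterification sorts the esters by electrophilicity, the primary allylic and the α-keto acetates being cleaved far faster than the conjugated trienoate of a hindered secondary alcohol, and the equatorial 9α configuration is the stable one should C9 enolise.

**Compound list**
1 | (2E,6E)-farnesol | CC(C)=CCC/C(C)=C/CC/C(C)=C/CO | starting material
2 | (2E,6E)-farnesyl bromide | CC(C)=CCC/C(C)=C/CC/C(C)=C/CBr | intermediate
3 | (2E,6E)-farnesyl diphosphate (triammonium salt, drawn as the acid) | CC(C)=CCC/C(C)=C/CC/C(C)=C/COP(=O)(O)OP(=O)(O)O | intermediate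
4 | (S)-germacrene A (enzyme-bound, not isolated) | C/C1=C\CC/C(C)=C/C[C@@H](C(C)=C)CC1 | intermediate
5 | (+)-aristolochene | C[C@H]1CCCC2=CC[C@H](C(C)=C)C[C@]12C | intermediate
6 | (4S,5R,7S)-eremophila-9,11-dien-8-one | C[C@H]1CCCC2=CC(=O)[C@H](C(C)=C)C[C@]12C | intermediate
7 | lithium C8=C9 enolate of 10αH-eremophil-11-en-8-one (not isolated) | [Li+].C[C@H]1CCC[C@H]2C=C([O-])[C@H](C(C)=C)C[C@]12C | intermediate
8 | trimethylsilyl enol ether (C8=C9) of 10αH-eremophil-11-en-8-one | C[C@H]1CCC[C@H]2C=C(O[Si](C)(C)C)[C@H](C(C)=C)C[C@]12C | intermediate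
9 | 9α-trimethylsilyloxy-11,12-epoxy-10αH-eremophilan-8-one, C11 epimers (not isolated) | C[C@H]1CCC[C@H]2[C@H](O[Si](C)(C)C)C(=O)[C@H](C3(C)CO3)C[C@]12C | intermediate
10 | 9α-hydroxy-11,12-epoxy-10αH-eremophilan-8-one, C11 epimers | C[C@H]1CCC[C@H]2[C@H](O)C(=O)[C@H](C3(C)CO3)C[C@]12C | intermediate
11 | (E)-9α,12-dihydroxy-10αH-eremophil-7(11)-en-8-one | C[C@H]1CCC[C@H]2[C@H](O)C(=O)/C(=C(\C)CO)C[C@]12C | intermediate
12 | (E)-9α,12-diacetoxy-10αH-eremophil-7(11)-en-8-one | C[C@H]1CCC[C@H]2[C@H](OC(C)=O)C(=O)/C(=C(\C)COC(C)=O)C[C@]12C | intermediate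
13 | (E)-9α,12-diacetoxy-3α-hydroxy-10αH-eremophil-7(11)-en-8-one | O[C@@H]1CC[C@H]2[C@H](OC(C)=O)C(=O)/C(=C(\C)COC(C)=O)C[C@]2(C)[C@H]1C | intermediate
14 | (E)-non-3-en-2-one | CCCCC/C=C/C(C)=O | starting material
15 | triethyl (E)-4-phosphonocrotonate | CCOC(=O)/C=C/CP(=O)(OCC)OCC | starting material
16 | ethyl (2E,4E,6E)-5-methyldodeca-2,4,6-trienoate | CCCCC/C=C/C(C)=C/C=C/C(=O)OCC | intermediate
17 | (2E,4E,6E)-5-methyldodeca-2,4,6-trienoic acid | CCCCC/C=C/C(C)=C/C=C/C(=O)O | intermediate
18 | (2E,4E,6E)-5-methyldodeca-2,4,6-trienoic 2,4,6-trichlorobenzoic anhydride (not isolated) | CCCCC/C=C/C(C)=C/C=C/C(=O)OC(=O)c1c(Cl)cc(Cl)cc1Cl | intermediate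
19 | (E)-9α,12-diacetoxy-8-oxo-10αH-eremophil-7(11)-en-3α-yl (2E,4E,6E)-5-methyldodeca-2,4,6-trienoate | CCCCC/C=C/C(C)=C/C=C/C(=O)O[C@@H]1CC[C@H]2[C@H](OC(C)=O)C(=O)/C(=C(\C)COC(C)=O)C[C@]2(C)[C@H]1C | intermediate
20 | CNP0226738.2 | CCCCC/C=C/C(C)=C/C=C/C(=O)O[C@@H]1CC[C@H]2[C@H](O)C(=O)/C(=C(\C)CO)C[C@]2(C)[C@H]1C | target

Total steps: 13. Longest linear sequence: 11 (steps 1–9, 12, 13).

**Steps most likely to fail**

**1. Step 9.**
- What may go wrong:
  - The substrate may not bind productively.
  - Oxygen may be delivered elsewhere, at C2, C1, the allylic C13 methyl or C6.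
  - Esterase traces may hydrolyse the acetates.
- The fallback uses known chemistry, sets out from 10 and returns at 19:
  - Ac2O and pyridine convert 10 into alkene-free 9α-acetoxy-11,12-epoxy-10αH-eremophilan-8-one F1.
  - Non-directed methylene oxidation follows, with [Fe((S,S)-PDP)(MeCN)2](SbF6)2, H2O2 and AcOH in MeCN. It should favour the ring A methylene farthest from the three withdrawing groups and give 9α-acetoxy-11,12-epoxy-10αH-eremophilane-3,8-dione F2. Material oxidised at C2 or C4 is removed by chromatography.
  - DBU, as in step 7, gives (E)-9α-acetoxy-12-hydroxy-10αH-eremophil-7(11)-ene-3,8-dione F3.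
  - Acetylation gives (E)-9α,12-diacetoxy-10αH-eremophil-7(11)-ene-3,8-dione F4.
  - LiBH(s-Bu)3 in THF at −78 °C reduces the saturated C3 ketone in preference to the hindered enone. Attack is equatorial because the axial path is blocked by C14, so the product is the axial alcohol (E)-9α,12-diacetoxy-3β-hydroxy-10αH-eremophil-7(11)-en-8-one F5.
  - A Mitsunobu reaction of F5 with 17 (PPh3, DIAD, toluene) inverts C3 and gives 19 directly.

**2. Step 7.**
- What may go wrong:
  - Alkene geometry may be poorly controlled in the ring opening.
  - E/Z scrambling may follow through the extended enolate.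
  - Z material may be lost by hemiketal closure and dehydration to a furan.
- The fallback replaces kinetic control by capping and recycling, sets out from 10 and returns at 12:
  - The DBU opening is followed in the same flask by Ac2O and DMAP. Then 11 and its isomer (Z)-9α,12-dihydroxy-10αH-eremophil-7(11)-en-8-one F6 are acetylated before F6 can close onto the C8 ketone.
  - Chromatography separates 12 from (Z)-9α,12-diacetoxy-10αH-eremophil-7(11)-en-8-one F7.
  - F7 is re-equilibrated by triplet-sensitised irradiation (thioxanthone, 365 nm, MeCN), and the mixture goes back to the column to give more 12.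

**3. Step 4.**
- What may go wrong:
  - Hydrogen may be abstracted at C1 or at the isopropenyl allylic positions.
  - Over-oxidation may occur.
  - The C11=C12 alkene may migrate into conjugation during work-up.
- The fallback sets out from 5 and returns at 6:
  - Dye-sensitised photooxygenation (O2, tetraphenylporphyrin, visible light, CH2Cl2, 0 °C) is a Schenck ene reaction that prefers the trisubstituted alkene. It should attack the α face and abstract H8 on the more crowded side of the alkene, where C8 is cis to C5. The product is 10α-hydroperoxyeremophila-8,11-diene F8.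
  - PPh3 reduces F8 to eremophila-8,11-dien-10α-ol F9.
  - Pyridinium chlorochromate, [C5H5NH][CrO3Cl], in CH2Cl2 carries out the Babler–Dauben oxidative transposition of this tertiary allylic alcohol to 6.

**Further compounds**
F1 | step 9 | 9α-acetoxy-11,12-epoxy-10αH-eremophilan-8-one (C11 epimers) | C[C@H]1CCC[C@H]2[C@H](OC(C)=O)C(=O)[C@H](C3(C)CO3)C[C@]12C
F2 | step 9 | 9α-acetoxy-11,12-epoxy-10αH-eremophilane-3,8-dione (C11 epimers) | C[C@H]1C(=O)CC[C@H]2[C@H](OC(C)=O)C(=O)[C@H](C3(C)CO3)C[C@]12C
F3 | step 9 | (E)-9α-acetoxy-12-hydroxy-10αH-eremophil-7(11)-ene-3,8-dione | C[C@H]1C(=O)CC[C@H]2[C@H](OC(C)=O)C(=O)/C(=C(\C)CO)C[C@]12C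
F4 | step 9 | (E)-9α,12-diacetoxy-10αH-eremophil-7(11)-ene-3,8-dione | C[C@H]1C(=O)CC[C@H]2[C@H](OC(C)=O)C(=O)/C(=C(\C)COC(C)=O)C[C@]12C
F5 | step 9 | (E)-9α,12-diacetoxy-3β-hydroxy-10αH-eremophil-7(11)-en-8-one | O[C@H]1CC[C@H]2[C@H](OC(C)=O)C(=O)/C(=C(\C)COC(C)=O)C[C@]2(C)[C@H]1C
F6 | step 7 | (Z)-9α,12-dihydroxy-10αH-eremophil-7(11)-en-8-one | C[C@H]1CCC[C@H]2[C@H](O)C(=O)/C(=C(/C)CO)C[C@]12C
F7 | step 7 | (Z)-9α,12-diacetoxy-10αH-eremophil-7(11)-en-8-one | C[C@H]1CCC[C@H]2[C@H](OC(C)=O)C(=O)/C(=C(/C)COC(C)=O)C[C@]12C
F8 | step 4 | 10α-hydroperoxyeremophila-8,11-diene | C[C@H]1CCC[C@@]2(OO)C=C[C@H](C(C)=C)C[C@]12C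
F9 | step 4 | eremophila-8,11-dien-10α-ol | C[C@H]1CCC[C@@]2(O)C=C[C@H](C(C)=C)C[C@]12C
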